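The ratio to watch is coupling partner used per substrate reacted, the partner price: it is one if each reacted substrate stops at first product, and two if each goes on to side product.

| flask | substrate | coupling partner | remark | time |
|---|---|---|---|---|
| Saturday's | 35 mM | 0.50 equiv (fed, over 15 min) | run made earlier |  |
| Monday's | 35 mM | 0.75 equiv (fed, over 15 min) | run made earlier |  |
| Wednesday's | 70 mM | 1 equiv (fed, over 15 min) | run made earlier |  |
| flask | 35 mM | 1.00 equiv (fed, over 15 min) |  | 2.0 d |

| run | time / h | substrate / % | first product / % |
|---|---|---|---|
| Saturday's | 4.00 | 64.3 | 27.0 |
| Saturday's | 6.00 | 61.1 | 28.7 |
| Saturday's | 8.00 | 62.5 | 29.4 |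
| Saturday's | 15.0 | 60.3 | 30.1 |
| Saturday's | 20.0 | 59.4 | 29.7 |
| Saturday's | 30.0 | 61.0 | 30.3 |
| Saturday's | 50.0 | 58.4 | 31.8 |
| Monday's | 6.00 | 48.1 | 35.8 |
| Monday's | 15.0 | 45.4 | 34.1 |
| Monday's | 20.0 | 43.6 | 33.9 |
| Monday's | 30.0 | 44.4 | 36.7 |
| Monday's | 40.0 | 44.1 | 35.7 |
| Monday's | 50.0 | 45.5 | 34.6 |
| Wednesday's | 10.0 | 32.1 | 33.9 |
| Wednesday's | 20.0 | 32.6 | 35.6 |
| Wednesday's | 30.0 | 31.4 | 34.9 |
| Wednesday's | 40.0 | 31.0 | 37.2 |
| Wednesday's | 50.0 | 33.3 | 36.0 |

(scatter of a reading: 1 percentage point)

1. which holds at 2.0 d: what has brought the reaction to rest, or that it has not come to rest (the coupling partner has run out first / all of the substrate has reacted / it is still moving)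
2. conversion of substrate at 2.0 d
3. amount of first product at 2.0 d, in percent of the substrate charged
4. amount of side product at 2.0 d, in percent of the substrate charged

- what was read earlier has a scatter of 1 percentage point, one standard deviation
- the reaction counts as stopped when no species that holds the substrate changes by six tenths of a point or more over the second half of the time

You don't read side product, so take it as the remainder. Wednesday's substrate readings stay flat, within their scatter, at a mean conversion of 67.9%, and with a mean of 35.5% first product, first product plus twice side product comes to 100% of the substrate charged. That matches Wednesday's charge of 1 equiv, so treat the coupling partner as the limiting reagent. Wednesday's flask then gives 1.47 equiv as its partner price, coupling partner used per substrate reacted.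

If the coupling partner is used up, conversion in your flask is its charge over its price, so with a price between one and two it lies between 50.0% and 100%. The late readings put the price at 1.24 equiv on Saturday and 1.35 equiv on Monday. I take it to keep rising with the charge, which lowers the ceiling to 73.9%. Wednesday has your charge at twice your concentration. If each step is one partner meeting one molecule, dilution slows both alike, leaves the price alone and stretches the clock: Wednesday's flatness by 10.0 h becomes 20.0 h here, shorter than 2.0 d. Wednesday's extreme readings, each with its scatter of 1 percentage point, narrow the estimate to 66.7% to 69.0%, and its price, a reading too, gives 67.9% conversion, 35.8% first product and 32.1% side product.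

The forecast, “should end like Wednesday's run”, says the coupling partner has run out first, with 68% conversion, 36% first product and 32% side product.

The flask gives 67.6% conversion, 35.3% first product and 32.4% side product: the coupling partner has run out first.

    double product + released group → side product (k = 9.12 /M/h)
    coupling partner + first product → double product + released group (k = 15.4 /M/h)
    substrate + coupling partner → first product + released group (k = 14.5 /M/h)

Of the coupling partner 0% is left in your flask, less than the 32% of the substrate. The partner price of your flask is 1.48 equiv. With the charge raised to 1.70 equiv, a neighbouring flask converts 93.3% at a price of 1.82 equiv. The price less one, times that conversion, gives 76.7% of the substrate charged as side product, and that flask holds 76.6%.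

(The runs stem from a simulated flask for an exercise; scatter was added.)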